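Ring B is not brought in as an arene; it is grown on the finished chromone as a cyclohexane-1,3-dione and aromatized last. The disconnection uses the resorcinol pattern of ring B: the C3' and C5' oxygens flank C4', and the C2' methoxy carbon is bonded to C1', which is attached to chromone C2. In one operation, a Michael–Claisen annulation of dimethyl methoxymalonate onto a chromon-2-yl butenone forms C1'–C2' and C3'–C4' and closes ring B with all three oxygens placed and already differentiated. The precursor is (E)-4-(5-hydroxy-6,7-dimethoxy-4-oxo-4H-chromen-2-yl)but-3-en-2-one, with a free 5-hydroxyl, reached by Wittig olefination of the chromone-2-carbaldehyde.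

Key step: step 5

Remark: the target is achiral; 11 to 14 are taken as racemates or diastereomer mixtures, and the 1,3-diones 12 to 14 are drawn as diketo tautomers although they should be largely enolic.

Step 1
Reactants: 1 3,4,5-trimethoxyphenol
Product: 2 1-(6-hydroxy-2,3,4-trimethoxyphenyl)ethan-1-one
Conditions: AcOH, BF3·OEt2, 90 °C; then H2O
Reagents that add atoms: acetic acid, CC(=O)O
Why: Friedel–Crafts acylation (O-acetylation followed by Fries rearrangement under BF3) of a strongly activated phenol should deliver the ortho-hydroxy ketone, held as its boron chelate; the two ortho positions of 1 are equivalent, so only one ketone can form.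

Step 2
Reactants: 2 1-(6-hydroxy-2,3,4-trimethoxyphenyl)ethan-1-one; 3 ethyl 2,2-diethoxyacetate
Product: 6 5,6,7-trimethoxy-4-oxo-4H-chromene-2-carbaldehyde, via diketone 4 (not isolated), via acetal chromone 5 (not isolated)
Conditions: NaH, THF, reflux; then AcOH, conc. aq. HCl, 60 °C
Reagents that add atoms: water, O
Why: Crossed Claisen condensation of the ketone enolate of 2 with an ester that does not self-condense gives the 1,3-diketone, which cyclodehydrates in acid to the 4-pyranone (the classical chromone synthesis from 2-hydroxyacetophenones) while the aqueous acid hydrolyses the diethyl acetal to the aldehyde.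

Step 3
Reactants: 6 5,6,7-trimethoxy-4-oxo-4H-chromene-2-carbaldehyde
Product: 7 5-hydroxy-6,7-dimethoxy-4-oxo-4H-chromene-2-carbaldehyde
Conditions: BCl3, CH2Cl2, −78 to 0 °C; then aq. HCl
Reagents that add atoms: none
Why: BCl3 forms a six-membered chelate between the C4 carbonyl and the peri C5 methoxy oxygen, so chloride should remove that methyl group alone (chelation-directed aryl methyl ether cleavage), a reaction routinely run in the presence of aryl aldehydes and non-chelated methoxy groups.

Step 4
Reactants: 7 5-hydroxy-6,7-dimethoxy-4-oxo-4H-chromene-2-carbaldehyde; 8 1-(triphenylphosphoranylidene)propan-2-one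
Product: 9 (E)-4-(5-hydroxy-6,7-dimethoxy-4-oxo-4H-chromen-2-yl)but-3-en-2-one
Conditions: CH2Cl2, rt
Reagents that add atoms: none
Why: Wittig olefination with a ketone-stabilised ylide, which is too weakly basic to deprotonate the chelated phenol, reacts only at the aldehyde and should give the E alkene under the usual thermodynamic control of stabilised ylides.

Step 5
Reactants: 9 (E)-4-(5-hydroxy-6,7-dimethoxy-4-oxo-4H-chromen-2-yl)but-3-en-2-one; 10 dimethyl 2-methoxymalonate
Product: 12 methyl 6-(5-hydroxy-6,7-dimethoxy-4-oxo-4H-chromen-2-yl)-1-methoxy-2,4-dioxocyclohexane-1-carboxylate (diastereomer mixture), via Michael adduct 11 (not isolated)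
Conditions: NaOMe (2.5 equiv), 10 (1.5 equiv), MeOH–THF, 0 °C to reflux; then aq. HCl, 0 °C
Reagents that add atoms: none
Why: Methoxide turns the 5-hydroxyl into its phenoxide and forms the methoxymalonate anion, which adds to the enone carbon bonded to chromone C2 (Michael addition, C1'–C2'); after proton exchange the CH3-side enolate of the ketone in adduct 11 attacks one ester group (Claisen condensation, C3'–C4'), methoxide leaves, and deprotonation of the new 1,3-dione at C4' makes the sequence irreversible. The closest known reaction type is the Michael–Claisen annulation of arylidene- and alkylideneacetones with malonic esters to 4-alkoxycarbonyl-5-substituted cyclohexane-1,3-diones, used here with a 2-substituted malonate. Ring B closes in the 6-(enolendo)-exo-trig mode, and no other enolate of 11 can reach an ester through a ring larger than four atoms. The two new stereocentres (the carbon bearing the chromone and the quaternary C(OMe)CO2Me carbon) are not controlled by any element of the substrate, so a mixture of racemic diastereomers is expected, which is harmless because both carbons become sp2 in ring B of the target. The selectivity needed is attack at the butenone β-carbon and not at chromone C2 or at the alkene carbon next to the acetyl group: the acetyl group is the stronger acceptor, the 5-phenoxide feeds electron density into the pyranone carbonyl and so lowers the electrophilicity of the chromone, C2 is fully substituted, and adducts from the other modes form reversibly and cannot cyclise, so they should drain into the dione enolate. An excess of the malonate keeps the methyl ketone of 9 from condensing with itself.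

Step 6
Reactants: 12 methyl 6-(5-hydroxy-6,7-dimethoxy-4-oxo-4H-chromen-2-yl)-1-methoxy-2,4-dioxocyclohexane-1-carboxylate
Product: 14 5-hydroxy-6,7-dimethoxy-2-(2-methoxy-3,5-dioxocyclohexyl)-4H-chromen-4-one (diastereomer mixture), via keto acid 13 (not isolated)
Conditions: 6 M aq. HCl, AcOH, 90 °C
Reagents that add atoms: none
Why: Acid hydrolysis of the methyl ester gives the β-keto acid 13, which should lose CO2 through the cyclic transition state of β-keto acids, while the chromone, the aryl methyl ethers and the α-methoxy ketone tolerate hot aqueous HCl; the C2' centre forms without control, which does not matter.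

Step 7
Reactants: 14 5-hydroxy-6,7-dimethoxy-2-(2-methoxy-3,5-dioxocyclohexyl)-4H-chromen-4-one
Product: 15 2-(3,5-dihydroxy-2-methoxyphenyl)-5-hydroxy-6,7-dimethoxy-4H-chromen-4-one
Conditions: Pd/C (10 wt% Pd), diglyme, reflux (ca. 160 °C), argon stream
Reagents that add atoms: none
Why: Dehydrogenation of a cyclohexane-1,3-dione (a dihydroresorcinol) to the resorcinol over palladium is an established aromatization that needs the loss of only one H2 (from C1' and C6') and removes both stereocentres, and the argon stream carries the H2 away so that it is not transferred to the chromone C2–C3 double bond.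

Compound list
1 | 3,4,5-trimethoxyphenol | COc1cc(O)cc(OC)c1OC | starting material
2 | 1-(6-hydroxy-2,3,4-trimethoxyphenyl)ethan-1-one | CC(=O)c1c(O)cc(OC)c(OC)c1OC | intermediate
3 | ethyl 2,2-diethoxyacetate | CCOC(=O)C(OCC)OCC | starting material
4 | 4,4-diethoxy-1-(6-hydroxy-2,3,4-trimethoxyphenyl)butane-1,3-dione | CCOC(OCC)C(=O)CC(=O)c1c(O)cc(OC)c(OC)c1OC | intermediate (not isolated)
5 | 2-(diethoxymethyl)-5,6,7-trimethoxy-4H-chromen-4-one | CCOC(OCC)c1cc(=O)c2c(OC)c(OC)c(OC)cc2o1 | intermediate (not isolated)
6 | 5,6,7-trimethoxy-4-oxo-4H-chromene-2-carbaldehyde | O=Cc1cc(=O)c2c(OC)c(OC)c(OC)cc2o1 | intermediate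
7 | 5-hydroxy-6,7-dimethoxy-4-oxo-4H-chromene-2-carbaldehyde | O=Cc1cc(=O)c2c(O)c(OC)c(OC)cc2o1 | intermediate
8 | 1-(triphenylphosphoranylidene)propan-2-one | CC(=O)C=P(c1ccccc1)(c1ccccc1)c1ccccc1 | starting material
9 | (E)-4-(5-hydroxy-6,7-dimethoxy-4-oxo-4H-chromen-2-yl)but-3-en-2-one | CC(=O)/C=C/c1cc(=O)c2c(O)c(OC)c(OC)cc2o1 | intermediate
10 | dimethyl 2-methoxymalonate | COC(C(=O)OC)C(=O)OC | starting material
11 | dimethyl 2-[1-(5-hydroxy-6,7-dimethoxy-4-oxo-4H-chromen-2-yl)-3-oxobutyl]-2-methoxymalonate (racemic) | CC(=O)CC(c1cc(=O)c2c(O)c(OC)c(OC)cc2o1)C(OC)(C(=O)OC)C(=O)OC | intermediate (not isolated)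
12 | methyl 6-(5-hydroxy-6,7-dimethoxy-4-oxo-4H-chromen-2-yl)-1-methoxy-2,4-dioxocyclohexane-1-carboxylate (diastereomer mixture) | COC(=O)C1(OC)C(=O)CC(=O)CC1c1cc(=O)c2c(O)c(OC)c(OC)cc2o1 | intermediate
13 | 6-(5-hydroxy-6,7-dimethoxy-4-oxo-4H-chromen-2-yl)-1-methoxy-2,4-dioxocyclohexane-1-carboxylic acid (diastereomer mixture) | OC(=O)C1(OC)C(=O)CC(=O)CC1c1cc(=O)c2c(O)c(OC)c(OC)cc2o1 | intermediate (not isolated)
14 | 5-hydroxy-6,7-dimethoxy-2-(2-methoxy-3,5-dioxocyclohexyl)-4H-chromen-4-one (diastereomer mixture) | COC1C(=O)CC(=O)CC1c1cc(=O)c2c(O)c(OC)c(OC)cc2o1 | intermediate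
15 | 2-(3,5-dihydroxy-2-methoxyphenyl)-5-hydroxy-6,7-dimethoxy-4H-chromen-4-one | COc1cc2oc(-c3cc(O)cc(O)c3OC)cc(=O)c2c(O)c1OC | target

Total step count: 7. Longest linear sequence: 7 steps (1 to 15).

Steps most likely to fail

Step 5 (ring B annulation). Conjugate addition of the hindered, fully substituted malonate anion may be slow and reversible, so that opening of the pyranone by methoxide or self-condensation of the methyl ketone overtakes ring closure. The fallback sets out from 9 and returns at 14; it separates the two bond formations and replaces the malonate by a mono-ester donor. Methyl methoxyacetate is converted (LiN(i-Pr)2, Me3SiCl, THF, −78 °C) into its ketene silyl acetal, 1,2-dimethoxy-1-(trimethylsilyloxy)ethene F1. This is added to 9 in a Mukaiyama–Michael reaction (TiCl4, CH2Cl2, −78 °C, the 5-hydroxyl tied up as its titanium phenoxide; attack is again expected β to the acetyl group) to give the δ-keto ester methyl 3-(5-hydroxy-6,7-dimethoxy-4-oxo-4H-chromen-2-yl)-2-methoxy-5-oxohexanoate F2. Dieckmann-type Claisen closure of this 5-oxohexanoate with KOt-Bu in THF, the established route from δ-keto esters to cyclohexane-1,3-diones, should give 14 directly, so that step 6 falls away.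

Step 7 (dehydrogenation). At the temperature that the palladium surface needs, methanol may be lost across C1'–C2' (aromatization without the 2'-methoxy group), or hydrogen may be transferred to the chromone double bond. The fallback sets out from 14 and returns at 15; it oxidises a silylated substrate at room temperature. Exhaustive silylation (t-BuMe2SiOTf, Et3N, CH2Cl2) should give the cross-conjugated dienol ether 5-[(tert-butyldimethylsilyl)oxy]-2-{3,5-bis[(tert-butyldimethylsilyl)oxy]-2-methoxycyclohexa-3,5-dien-1-yl}-6,7-dimethoxy-4H-chromen-4-one F3 (a regioisomeric dienol ether would converge). DDQ in toluene at room temperature should dehydrogenate this cyclohexadiene to 5-[(tert-butyldimethylsilyl)oxy]-2-{3,5-bis[(tert-butyldimethylsilyl)oxy]-2-methoxyphenyl}-6,7-dimethoxy-4H-chromen-4-one F4, whose silyl ethers shield the resorcinol from over-oxidation. Bu4NF buffered with AcOH in THF then releases 15.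

Step 6 (hydrolysis and decarboxylation). Hydrolysis of the neopentyl-type ester may be slow, and the prolonged heating in acid then needed may open the 1,3-dione by retro-Claisen cleavage. The fallback sets out from 10 (with 9) and returns at 13; it uses an ester that acid removes at room temperature. Half-saponification of 10 (KOH, 1 equiv, MeOH, 0 °C) gives 2,3-dimethoxy-3-oxopropanoic acid F5, and tert-butylation (Boc2O, DMAP, t-BuOH) gives tert-butyl methyl 2-methoxymalonate F6. Annulation with 9 under the conditions of step 5, in which only the methyl ester can serve as the Claisen acceptor, should pass through the Michael adduct 1-tert-butyl 3-methyl 2-[1-(5-hydroxy-6,7-dimethoxy-4-oxo-4H-chromen-2-yl)-3-oxobutyl]-2-methoxypropanedioate F7 (not isolated) to tert-butyl 6-(5-hydroxy-6,7-dimethoxy-4-oxo-4H-chromen-2-yl)-1-methoxy-2,4-dioxocyclohexane-1-carboxylate F8. CF3CO2H in CH2Cl2 at room temperature cleaves the tert-butyl ester to keto acid 13, which loses CO2 on gentle warming to give 14.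

Further compounds
F1 | step 5 | 1,2-dimethoxy-1-(trimethylsilyloxy)ethene (E/Z mixture) | COC=C(OC)O[Si](C)(C)C
F2 | step 5 | methyl 3-(5-hydroxy-6,7-dimethoxy-4-oxo-4H-chromen-2-yl)-2-methoxy-5-oxohexanoate (diastereomer mixture) | COC(=O)C(OC)C(CC(C)=O)c1cc(=O)c2c(O)c(OC)c(OC)cc2o1
F3 | step 7 | 5-[(tert-butyldimethylsilyl)oxy]-2-{3,5-bis[(tert-butyldimethylsilyl)oxy]-2-methoxycyclohexa-3,5-dien-1-yl}-6,7-dimethoxy-4H-chromen-4-one (diastereomer mixture) | COC1C(c2cc(=O)c3c(O[Si](C)(C)C(C)(C)C)c(OC)c(OC)cc3o2)C=C(O[Si](C)(C)C(C)(C)C)C=C1O[Si](C)(C)C(C)(C)C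
F4 | step 7 | 5-[(tert-butyldimethylsilyl)oxy]-2-{3,5-bis[(tert-butyldimethylsilyl)oxy]-2-methoxyphenyl}-6,7-dimethoxy-4H-chromen-4-one | COc1c(O[Si](C)(C)C(C)(C)C)cc(O[Si](C)(C)C(C)(C)C)cc1-c1cc(=O)c2c(O[Si](C)(C)C(C)(C)C)c(OC)c(OC)cc2o1
F5 | step 6 | 2,3-dimethoxy-3-oxopropanoic acid (racemic) | COC(C(=O)O)C(=O)OC
F6 | step 6 | tert-butyl methyl 2-methoxymalonate (racemic) | COC(C(=O)OC)C(=O)OC(C)(C)C
F7 | step 6 | 1-tert-butyl 3-methyl 2-[1-(5-hydroxy-6,7-dimethoxy-4-oxo-4H-chromen-2-yl)-3-oxobutyl]-2-methoxypropanedioate (diastereomer mixture) | CC(=O)CC(c1cc(=O)c2c(O)c(OC)c(OC)cc2o1)C(OC)(C(=O)OC)C(=O)OC(C)(C)C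
F8 | step 6 | tert-butyl 6-(5-hydroxy-6,7-dimethoxy-4-oxo-4H-chromen-2-yl)-1-methoxy-2,4-dioxocyclohexane-1-carboxylate (diastereomer mixture) | COC1(C(=O)OC(C)(C)C)C(=O)CC(=O)CC1c1cc(=O)c2c(O)c(OC)c(OC)cc2o1
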